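**Strategy.** The side chain is numbered C1 (ylidene carbon on the tetronate ring) to C13 (CH2 on the furan ring). Everything rests on the C5–C6 bond, where the sp3 CH2 carbon C5 meets the methyl-bearing sp2 carbon C6 of the (Z)-C6=C7 olefin. A B-alkyl Suzuki–Miyaura coupling makes this bond and carries the Z geometry of an iodoalkene into the product in one operation. Its precursors are a (Z)-ylidene O-methyl tetronate that carries the (S)-C2 stereocenter and a terminal C4=C5 vinyl group, hydroborated in the flask, and a (Z)-2-iodoalkene that already holds the (E)-C10=C11 olefin and the 3-furyl ring. O-Demethylation of the coupled product then gives the target.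

Key step: step 13

Remark: 3-methyltetronic acid is taken as a purchasable building block; the target stereocenter (side-chain C2) is S, and the racemic carbinol center made in step 3 is destroyed in step 4.

Step 1
Reactants: 1 3-bromofuran
Product: 3 3-(furan-3-yl)propan-1-ol, via 3-lithiofuran 2 (not isolated)
Conditions: n-BuLi, Et2O, −78 °C; then oxetane, BF3·OEt2, −78 °C
Reagents that add atoms: oxetane C1COC1
Why: Bromine–lithium exchange at −78 °C (cold enough to stop migration of lithium to furan C2) gives 3-lithiofuran, which opens BF3-activated oxetane by SN2 attack at a CH2 carbon, a Lewis-acid-promoted oxetane opening by an organolithium.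

Step 2
Reactants: 3 3-(furan-3-yl)propan-1-ol
Product: 4 3-(furan-3-yl)propanal
Conditions: Dess–Martin periodinane, CH2Cl2, 0 °C to rt
Reagents that add atoms: none
Why: Dess–Martin oxidation of a primary alcohol stops at the aldehyde and should leave the furan untouched.

Step 3
Reactants: 4 3-(furan-3-yl)propanal
Product: 5 5-(furan-3-yl)-2-methylpent-1-en-3-ol (racemic)
Conditions: CH2=C(CH3)MgBr, THF, −78 to 0 °C
Reagents that add atoms: isopropenylmagnesium bromide C=C(C)[Mg]Br
Why: Grignard 1,2-addition to the aldehyde should give the 2-methyl allylic alcohol needed for the rearrangement; its carbinol center need not be controlled.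

Step 4
Reactants: 5 5-(furan-3-yl)-2-methylpent-1-en-3-ol
Product: 7 ethyl (4E)-7-(furan-3-yl)-4-methylhept-4-enoate, via mixed ketene acetal 6 (not isolated)
Conditions: CH3C(OEt)3 (excess), EtCO2H (cat.), 140 °C, EtOH distilled off
Reagents that add atoms: triethyl orthoacetate CC(OCC)(OCC)OCC
Why: Johnson–Claisen rearrangement, in which the ketene acetal formed by orthoester exchange undergoes a [3,3]-sigmatropic shift through a chair with the furylethyl group equatorial, which should set the (E)-trisubstituted olefin.

Step 5
Reactants: 7 ethyl (4E)-7-(furan-3-yl)-4-methylhept-4-enoate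
Product: 8 (4E)-7-(furan-3-yl)-4-methylhept-4-enal
Conditions: i-Bu2AlH (1.1 equiv), CH2Cl2, −78 °C; then aq. potassium sodium tartrate
Reagents that add atoms: none
Why: Partial ester reduction at −78 °C should stop at the tetrahedral aluminium hemiacetal, which releases the aldehyde only on work-up.

Step 6
Reactants: 8 (4E)-7-(furan-3-yl)-4-methylhept-4-enal
Product: 9 3-[(3E,7Z)-8-iodo-4-methylnona-3,7-dien-1-yl]furan
Conditions: EtPPh3I, n-BuLi, THF, rt; I2, −78 °C; NaN(SiMe3)2, −20 °C; then 8, −78 to −20 °C
Reagents that add atoms: ethyltriphenylphosphonium iodide CC[P+](c1ccccc1)(c1ccccc1)c1ccccc1.[I-]; iodine II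
Why: Stork–Zhao olefination, in which the α-iodo ylide reacts under kinetic control like a non-stabilised ylide and should give the (Z)-2-iodoalkene with iodine cis to the chain; iodine is consumed before the furan-bearing aldehyde is added.

Step 7
Reactants: 10 (4R)-4-benzyl-3-propanoyl-1,3-oxazolidin-2-one
Product: 12 (4R)-4-benzyl-3-[(2S)-2-methylpent-4-enoyl]-1,3-oxazolidin-2-one, via sodium (Z)-enolate 11 (not isolated)
Conditions: NaN(SiMe3)2, THF, −78 °C; then allyl iodide, −78 to −45 °C
Reagents that add atoms: allyl iodide C=CCI
Why: Evans asymmetric alkylation, in which allyl iodide attacks the chelated (Z)-enolate on the face opposite the benzyl group of the (R)-auxiliary, which should set the (S)-methyl stereocenter.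

Step 8
Reactants: 12 (4R)-4-benzyl-3-[(2S)-2-methylpent-4-enoyl]-1,3-oxazolidin-2-one
Product: 13 (2S)-2-methylpent-4-en-1-ol
Conditions: LiBH4, MeOH (1 equiv), Et2O, 0 °C
Reagents that add atoms: none
Why: Reductive cleavage of the N-acyl oxazolidinone by hydride attack at the exocyclic carbonyl should give the primary alcohol without touching the α-stereocenter and free the auxiliary.

Step 9
Reactants: 13 (2S)-2-methylpent-4-en-1-ol
Product: 14 (2S)-2-methylpent-4-enal
Conditions: Dess–Martin periodinane, CH2Cl2, 0 °C to rt; concentrated cold and used at once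
Reagents that add atoms: none
Why: Dess–Martin oxidation under near-neutral conditions should give the volatile α-chiral aldehyde without epimerisation.

Step 10
Reactants: 15 4-hydroxy-3-methylfuran-2(5H)-one (3-methyltetronic acid)
Product: 16 4-methoxy-3-methylfuran-2(5H)-one
Conditions: Me2SO4, K2CO3, acetone, reflux
Reagents that add atoms: dimethyl sulfate COS(=O)(=O)OC
Why: O-alkylation of the vinylogous carboxylic acid at the C4 oxygen (Williamson-type methylation) should give the vinylogous methyl ester, which protects the acidic OH through steps 11 to 13.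

Step 11
Reactants: 16 4-methoxy-3-methylfuran-2(5H)-one; 14 (2S)-2-methylpent-4-enal
Product: 18 5-[(2S)-1-hydroxy-2-methylpent-4-en-1-yl]-4-methoxy-3-methylfuran-2(5H)-one (diastereomer mixture), via lithium furanolate 17 (not isolated)
Conditions: LiN(i-Pr)2, THF, −78 °C; then 14, −78 °C; AcOH quench
Reagents that add atoms: none
Why: γ-Deprotonation at ring C5 gives the aromatic lithium furanolate, whose aldol addition at C5 to the aldehyde at −78 °C should outrun enolisation of the α-chiral aldehyde; the two new centers are removed in step 12.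

Step 12
Reactants: 18 5-[(2S)-1-hydroxy-2-methylpent-4-en-1-yl]-4-methoxy-3-methylfuran-2(5H)-one
Product: 20 (5Z)-4-methoxy-3-methyl-5-[(2S)-2-methylpent-4-en-1-ylidene]furan-2(5H)-one, via mesylate 19 (not isolated)
Conditions: MsCl, Et3N, CH2Cl2, 0 °C; then DBU, 0 °C to rt
Reagents that add atoms: none
Why: Mesylation followed by E1cB elimination through the furanolate formed at the acidic C5–H should give the conjugated ylidene, with the (Z)-isomer favoured because the chain turns away from the 4-methoxy group, while the (S)-center is not at the acidic position.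

Step 13
Reactants: 20 (5Z)-4-methoxy-3-methyl-5-[(2S)-2-methylpent-4-en-1-ylidene]furan-2(5H)-one; 9 3-[(3E,7Z)-8-iodo-4-methylnona-3,7-dien-1-yl]furan
Product: 22 (5Z)-5-[(2S,6Z,10E)-13-(furan-3-yl)-2,6,10-trimethyltrideca-6,10-dien-1-ylidene]-4-methoxy-3-methylfuran-2(5H)-one, via B-alkyl-9-BBN borane 21 (not isolated)
Conditions: 9-BBN dimer, THF, 0 °C to rt; H2O; then 9, PdCl2(dppf) (5 mol%), AsPh3, Cs2CO3, DMF/THF/H2O, rt
Reagents that add atoms: none
Why: 9-BBN adds anti-Markovnikov to the monosubstituted C4=C5 vinyl group of 20 to give the primary alkylborane 21; zerovalent palladium formed from PdCl2(dppf) inserts into the C–I bond of 9 with retention, the base-activated borate transfers its primary alkyl group to palladium, and reductive elimination forms the C5–C6 bond. The closest known reaction type is the B-alkyl Suzuki–Miyaura coupling of a 9-BBN alkylborane with a (Z)-2-iodoalkene. No ring is closed and no stereocenter is formed; the (S)-C2 center is three bonds from boron and is not touched, and the C6=C7 olefin should keep the Z geometry of 9 because oxidative addition and reductive elimination both proceed with retention. The step needs chemoselective hydroboration of the terminal alkene over the trisubstituted ylidene C=C, the tetrasubstituted ring C=C and the lactone C=O of 20, which the bulk and low hydride reactivity of 9-BBN should secure; the furan and olefins of 9 never meet free borane because excess 9-BBN is quenched with water before 9 is added. β-Hydride elimination from the alkylpalladium should be held back by the wide-bite-angle dppf ligand and AsPh3 at room temperature.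

Step 14
Reactants: 22 (5Z)-5-[(2S,6Z,10E)-13-(furan-3-yl)-2,6,10-trimethyltrideca-6,10-dien-1-ylidene]-4-methoxy-3-methylfuran-2(5H)-one
Product: 23 (5Z)-5-[(2S,6Z,10E)-13-(furan-3-yl)-2,6,10-trimethyltrideca-6,10-dien-1-ylidene]-4-hydroxy-3-methylfuran-2(5H)-one
Conditions: LiCl, DMSO, 60 °C; then 0.5 M aq. HCl, 0 °C
Reagents that add atoms: none
Why: SN2 O-demethylation of the vinylogous methyl ester by chloride in a dipolar aprotic solvent (the tetronate anion is a good leaving group) is neutral and should spare the furan, the olefins and the ylidene; brief cold acidification frees the tetronic acid.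

**Compound list**

1 | 3-bromofuran | Brc1ccoc1 | starting material
2 | 3-lithiofuran | [Li]c1ccoc1 | intermediate
3 | 3-(furan-3-yl)propan-1-ol | OCCCc1ccoc1 | intermediate
4 | 3-(furan-3-yl)propanal | O=CCCc1ccoc1 | intermediate
5 | 5-(furan-3-yl)-2-methylpent-1-en-3-ol (racemic) | C=C(C)C(O)CCc1ccoc1 | intermediate
6 | 3-[3-(1-ethoxyethenyloxy)-4-methylpent-4-en-1-yl]furan (mixed ketene acetal) | C=C(OCC)OC(CCc1ccoc1)C(C)=C | intermediate
7 | ethyl (4E)-7-(furan-3-yl)-4-methylhept-4-enoate | CCOC(=O)CC/C(C)=C/CCc1ccoc1 | intermediate
8 | (4E)-7-(furan-3-yl)-4-methylhept-4-enal | O=CCC/C(C)=C/CCc1ccoc1 | intermediate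
9 | 3-[(3E,7Z)-8-iodo-4-methylnona-3,7-dien-1-yl]furan | I/C(C)=C\CC/C(C)=C/CCc1ccoc1 | intermediate
10 | (4R)-4-benzyl-3-propanoyl-1,3-oxazolidin-2-one | CCC(=O)N1[C@H](Cc2ccccc2)COC1=O | starting material
11 | sodium (Z)-enolate of 10 | C/C=C(\[O-])N1[C@H](Cc2ccccc2)COC1=O.[Na+] | intermediate
12 | (4R)-4-benzyl-3-[(2S)-2-methylpent-4-enoyl]-1,3-oxazolidin-2-one | C=CC[C@H](C)C(=O)N1[C@H](Cc2ccccc2)COC1=O | intermediate
13 | (2S)-2-methylpent-4-en-1-ol | C=CC[C@H](C)CO | intermediate
14 | (2S)-2-methylpent-4-enal | C=CC[C@H](C)C=O | intermediate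
15 | 4-hydroxy-3-methylfuran-2(5H)-one (3-methyltetronic acid) | CC1=C(O)COC1=O | starting material
16 | 4-methoxy-3-methylfuran-2(5H)-one | CC1=C(OC)COC1=O | intermediate
17 | lithium 4-methoxy-3-methylfuran-2-olate | [Li+].[O-]c1occ(OC)c1C | intermediate
18 | 5-[(2S)-1-hydroxy-2-methylpent-4-en-1-yl]-4-methoxy-3-methylfuran-2(5H)-one (diastereomer mixture) | C=CC[C@H](C)C(O)C1OC(=O)C(C)=C1OC | intermediate
19 | methanesulfonate of 18 | C=CC[C@H](C)C(OS(C)(=O)=O)C1OC(=O)C(C)=C1OC | intermediate
20 | (5Z)-4-methoxy-3-methyl-5-[(2S)-2-methylpent-4-en-1-ylidene]furan-2(5H)-one | CC1=C(OC)/C(=C/[C@@H](C)CC=C)OC1=O | intermediate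
21 | (5Z)-5-[(2S)-5-(9-borabicyclo[3.3.1]nonan-9-yl)-2-methylpentylidene]-4-methoxy-3-methylfuran-2(5H)-one | CC1=C(OC)/C(=C/[C@@H](C)CCCB2C3CCCC2CCC3)OC1=O | intermediate
22 | (5Z)-5-[(2S,6Z,10E)-13-(furan-3-yl)-2,6,10-trimethyltrideca-6,10-dien-1-ylidene]-4-methoxy-3-methylfuran-2(5H)-one | CC1=C(OC)/C(=C/[C@@H](C)CCC/C(C)=C\CC/C(C)=C/CCc2ccoc2)OC1=O | intermediate
23 | (5Z)-5-[(2S,6Z,10E)-13-(furan-3-yl)-2,6,10-trimethyltrideca-6,10-dien-1-ylidene]-4-hydroxy-3-methylfuran-2(5H)-one | CC1=C(O)/C(=C/[C@@H](C)CCC/C(C)=C\CC/C(C)=C/CCc2ccoc2)OC1=O | target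

**Step count.** Total: 14 steps. Longest linear sequence: 8 steps (steps 1 to 6, then 13 and 14); the other branch runs through steps 7, 8, 9, 11 and 12, with step 10 as a one-step side branch.

**Steps most likely to fail**

Step 13. Under the aqueous carbonate of the coupling the borane may transfer its alkyl group too slowly, so that protodeboronation, hydrolysis of the tetronate lactone and reduction of the iodoalkene compete. The fallback replaces the boron route by a base-free Negishi coupling. Setting out from 20, hydroboration with 9-BBN and oxidation with NaBO3·4H2O would give (5Z)-5-[(2S)-5-hydroxy-2-methylpentylidene]-4-methoxy-3-methylfuran-2(5H)-one F1. I2, PPh3 and imidazole in CH2Cl2 would turn it into (5Z)-5-[(2S)-5-iodo-2-methylpentylidene]-4-methoxy-3-methylfuran-2(5H)-one F2. Insertion of activated Zn (LiCl, THF, 40 °C) would give {(4S,5Z)-5-[3-methoxy-4-methyl-5-oxofuran-2(5H)-ylidene]-4-methylpentyl}zinc iodide F3, and its coupling with 9 under Pd(PPh3)4 in THF/DMA should give 22, where the route is rejoined.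

Step 6. The α-iodo ylide may decompose or lose iodine before it meets the aldehyde, and the olefination may then give poor conversion and a mixture of olefin geometries. The fallback builds the haloalkene stepwise by cross-coupling instead of by a halogenated ylide. Setting out from 8, Ramirez dibromo-olefination (CBr4, PPh3, Et3N, CH2Cl2, 0 °C) would give 3-[(3E)-8,8-dibromo-4-methylocta-3,7-dien-1-yl]furan F4. Trans-selective Negishi monomethylation (Me2Zn, PdCl2(DPEphos), THF) should replace the bromine trans to the chain and give 3-[(3E,7Z)-8-bromo-4-methylnona-3,7-dien-1-yl]furan F5. This bromide would take the place of 9 in step 13, with Pd(P(t-Bu)3)2 as catalyst to keep the geometry, and rejoin the route at 22.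

Step 12. The E1cB elimination may give both ylidene geometries, and long contact with DBU may remove the allylic C2 proton through the extended enolate and erode the stereocenter. The fallback sets the geometry by thermodynamic equilibration instead of by kinetic control of the elimination. Setting out from 18, mesylation and a short elimination at 0 °C would be stopped early, and the (5E)-4-methoxy-3-methyl-5-[(2S)-2-methylpent-4-en-1-ylidene]furan-2(5H)-one F6 formed beside 20 would be isomerised with catalytic I2 in CH2Cl2 under visible light. The (5Z)-isomer, in which the chain avoids the 4-methoxy group, is expected to be the more stable one, so the material rejoins the route at 20.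

**Further compounds**

F1 | step 13 | (5Z)-5-[(2S)-5-hydroxy-2-methylpentylidene]-4-methoxy-3-methylfuran-2(5H)-one | CC1=C(OC)/C(=C/[C@@H](C)CCCO)OC1=O
F2 | step 13 | (5Z)-5-[(2S)-5-iodo-2-methylpentylidene]-4-methoxy-3-methylfuran-2(5H)-one | CC1=C(OC)/C(=C/[C@@H](C)CCCI)OC1=O
F3 | step 13 | {(4S,5Z)-5-[3-methoxy-4-methyl-5-oxofuran-2(5H)-ylidene]-4-methylpentyl}zinc iodide | CC1=C(OC)/C(=C/[C@@H](C)CCC[Zn]I)OC1=O
F4 | step 6 | 3-[(3E)-8,8-dibromo-4-methylocta-3,7-dien-1-yl]furan | BrC(Br)=CCC/C(C)=C/CCc1ccoc1
F5 | step 6 | 3-[(3E,7Z)-8-bromo-4-methylnona-3,7-dien-1-yl]furan | Br/C(C)=C\CC/C(C)=C/CCc1ccoc1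
F6 | step 12 | (5E)-4-methoxy-3-methyl-5-[(2S)-2-methylpent-4-en-1-ylidene]furan-2(5H)-one | CC1=C(OC)/C(=C\[C@@H](C)CC=C)OC1=O
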